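**Strategy.** Everything rests on breaking the C6–C7 bond of the cyclopentane (ring C6–C7–C8–C9–C10) back to a cis-fused cyclobutanol. The strained four-membered ring C6–C8–C9–C10, with its carbinol C8 next to the tertiary epoxide carbon C7, is the feature exploited. In one operation a Lewis acid semipinacol shift moves C6 from C8 to C7, enlarging the ring to the cyclopentanone, creating quaternary C7 stereospecifically and leaving the C11 benzylic alcohol for Friedel–Crafts closure of the oxepine. The precursor is a bicyclo[5.2.0] epoxy cyclobutanol that already carries the C10 aryl ether, built from (+)-2-carene by ring homologation, C–O coupling, ketene [2+2], alkenylcerium addition and Shi epoxidation.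

Key step: step 11

Remark: locants are those of the terpenoid core (C1 CHCH3, C2/C3 ring CH2, C4/C5 cyclopropane CH, C6 ring-fusion CH, C7 quaternary C–CH3, C8/C9 cyclopentane CH2, C10 ring-fusion C–O, C11 CHPh, C12 CMe2); 2-carene has no C10, so it is added by one-carbon homologation before the seven-membered ring is closed, and both enantiomers of the fructose-derived Shi ketone are assumed to be purchasable.

**Route**

Step 1
Reactants: 1 (+)-2-carene
Product: 3 (1S,3R)-2,2-dimethyl-3-(3-oxobutyl)cyclopropane-1-carbaldehyde, via ozonide 2 (not isolated)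
Conditions: O3, CH2Cl2, −78 °C; then Me2S, −78 °C → rt
Reagents that add atoms: ozone, [O-][O+]=O
Why: Ozonolysis with reductive work-up cleaves the only C=C bond and leaves the cis-cyclopropane untouched, so the two cyclopropane stereocentres (later C4 and C5) come from the chiral pool.

Step 2
Reactants: 3 keto aldehyde
Product: 5 2-[(1S,3R)-2,2-dimethyl-3-(3-oxobutyl)cyclopropyl]acetaldehyde, via enol ether 4 (not isolated)
Conditions: Ph3P(CH2OMe)Cl, KHMDS, THF, 0 °C; add 3, −78 → −20 °C; then 1 M HCl, THF, 0 °C → rt
Reagents that add atoms: (methoxymethyl)triphenylphosphonium chloride, COC[P+](c1ccccc1)(c1ccccc1)c1ccccc1.[Cl-]; water, O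
Why: Wittig methoxymethylenation is much faster at the aldehyde than at the methyl ketone at low temperature, and mild acid hydrolysis of the enol ether then gives the one-carbon homologue that supplies C10 without opening the cyclopropane.

Step 3
Reactants: 5 homologated keto aldehyde
Product: 6 (1S,7R)-4,8,8-trimethylbicyclo[5.1.0]oct-3-ene
Conditions: TiCl3(DME)1.5, Zn–Cu couple, DME, reflux, slow addition of 5
Reagents that add atoms: none
Why: Intramolecular McMurry coupling of the keto aldehyde on low-valent titanium closes the seven-membered ring as the trisubstituted C10=C1 alkene, and neither ketyl centre is adjacent to the cyclopropane, so ring opening is not expected.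

Step 4
Reactants: 6 cycloheptene
Product: 8 (1S,3S,4S,7R)-4,8,8-trimethylbicyclo[5.1.0]octan-3-ol, via alkylborane 7 (not isolated)
Conditions: 9-BBN, THF, 65 °C; then NaOH, H2O2, 0 °C → rt
Reagents that add atoms: hydrogen peroxide, OO
Why: Hydroboration–oxidation puts boron on the less substituted C10 and adds H and B syn from the face away from the cyclopropane CMe2 group (the facial bias known for 3-carene), which sets C1 with its methyl on the cyclopropane side.

Step 5
Reactants: 8 secondary alcohol
Product: 9 (1S,4S,7R)-4,8,8-trimethylbicyclo[5.1.0]octan-3-one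
Conditions: Dess–Martin periodinane, NaHCO3, CH2Cl2, 0 °C → rt
Reagents that add atoms: none
Why: Dess–Martin oxidation under buffered, non-enolising conditions gives the C10 ketone without epimerising the adjacent C1 stereocentre.

Step 6
Reactants: 9 ketone
Product: 11 (1R,4S,7R)-4,8,8-trimethylbicyclo[5.1.0]oct-2-en-3-yl trifluoromethanesulfonate, via lithium enolate 10 (not isolated)
Conditions: LDA, THF, −78 °C; then PhNTf2, −78 → 0 °C
Reagents that add atoms: N-phenylbis(trifluoromethanesulfonimide), O=S(=O)(N(c1ccccc1)S(=O)(=O)C(F)(F)F)C(F)(F)F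
Why: Kinetic deprotonation takes a proton from the C6 methylene in preference to the C1 methine, and O-sulfonylation of this enolate gives the C10=C6 enol triflate with C1 untouched.

Step 7
Reactants: 11 enol triflate; 12 3,5-bis(benzyloxy)phenol
Product: 13 (1R,4S,7R)-3-[3,5-bis(benzyloxy)phenoxy]-4,8,8-trimethylbicyclo[5.1.0]oct-2-ene
Conditions: Pd2(dba)3 (2.5 mol %), 2-(di-tert-butylphosphino)biphenyl (10 mol %), NaOtBu, toluene, 80 °C
Reagents that add atoms: none
Why: Palladium-catalysed C–O cross-coupling of alkenyl triflates with phenols (Buchwald–Hartwig-type etherification with a bulky biarylphosphine) forms the C10–O aryl ether bond without moving the double bond.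

Step 8
Reactants: 13 aryl enol ether; 14 trichloroacetyl chloride
Product: 17 cis-fused 3-aryloxy cyclobutanone, via dichloroketene 15 (not isolated), via dichlorocyclobutanone 16 (not isolated)
Conditions: Cl3CCOCl, Zn–Cu couple, Et2O–DME, 0 °C → rt; filter; then Zn, AcOH, rt
Reagents that add atoms: none
Why: Dichloroketene [2+2] cycloaddition to an enol ether joins the ketene carbonyl carbon to the nucleophilic C6 and the CCl2 carbon to the oxygen-bearing C10, necessarily cis and from the face opposite to the cyclopropane CMe2 group and the C1 methyl (this sets C6 and C10), and zinc–acetic acid dechlorination then gives the cyclobutanone as in the standard preparation of 3-alkoxycyclobutanones.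

Step 9
Reactants: 17 cyclobutanone; 18 (E)-(2-bromoprop-1-en-1-yl)benzene
Product: 21 allylic cyclobutanol, via alkenyllithium 19 (not isolated), via alkenylcerium dichloride 20 (not isolated)
Conditions: 18, t-BuLi (2 equiv), Et2O, −78 °C; CeCl3, THF, −78 °C; then 17, −78 °C; NH4Cl work-up
Reagents that add atoms: none
Why: Bromine–lithium exchange keeps the alkene geometry, and the organocerium reagent, nucleophilic but scarcely basic, adds 1,2 to the enolisable β-aryloxy cyclobutanone from its convex face without expelling aryloxide; the C8 configuration is erased in step 11 and is not critical.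

Step 10
Reactants: 21 allylic cyclobutanol
Product: 22 epoxy cyclobutanol with a (2R,3S)-2-methyl-3-phenyloxiran-2-yl group on C8
Conditions: ent-Shi ketone (L-fructose-derived, 0.3 equiv), KHSO5 (Oxone), K2CO3, Bu4NHSO4, Na2B4O7–Na2EDTA buffer, MeCN–CH2(OMe)2–H2O, 0 °C
Reagents that add atoms: potassium peroxymonosulfate, [K+].[O-]S(=O)(=O)OO
Why: Shi epoxidation of E-trisubstituted styrenes is reagent-controlled through the spiro transition state; as the D-fructose ketone gives the (R)-benzylic carbon with trans-β-methylstyrene, the enantiomeric ketone is needed for the (2R,3S)-oxirane whose C7 configuration step 11 will invert.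

Step 11
Reactants: 22 epoxy cyclobutanol
Product: 23 cyclopentanone with quaternary C7 bearing CH3 and the (S)-hydroxy(phenyl)methyl group (C11)
Conditions: BF3·OEt2 (1.1 equiv), CH2Cl2, −78 °C; Et3N quench at −78 °C
Reagents that add atoms: none
Why: BF3 activates the epoxide oxygen, the C7–O bond starts to break at the tertiary carbon and the cyclobutane bond C8–C6 lying anti-periplanar to it migrates in concert while the C8 hydroxyl oxygen forms the carbonyl, which is a semipinacol rearrangement of a 2,3-epoxy alcohol. The closest known reaction type is the Lewis-acid ring expansion of 1-oxiranylcyclobutanols to 2-(1-hydroxyalkyl)cyclopentanones. The cyclopentanone ring C6–C7–C8–C9–C10 is closed not by a cyclisation but by one-carbon enlargement of the cyclobutane through the 1,2-shift, driven by release of cyclobutane and epoxide strain and by C=O formation. The single new stereocentre, quaternary C7, forms with inversion because C6 enters anti to the departing oxygen, so it is controlled entirely by the oxirane configuration set in step 10, while C6 migrates with retention and C10 and C11 are untouched. The step needs cleavage of C7–O and not of the benzylic C11–O bond, secured by the σ-participation available only at C7 and by the low temperature, and migration of C6 and not C9, secured by C6 being a secondary, cyclopropyl-substituted carbon whereas C9 is a primary methylene. A cold amine quench removes the Lewis acid before retro-aldol cleavage or loss of the C10 aryloxide can set in.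

Step 12
Reactants: 23 hydroxy ketone
Product: 24 diol (C8 carbinol of either configuration)
Conditions: NaBH4, CeCl3·7H2O, MeOH–THF, −78 → −40 °C
Reagents that add atoms: none
Why: Luche-type borohydride reduction at low temperature removes the carbonyl that would otherwise allow retro-aldol cleavage at C7–C11 and β-elimination of the C10 aryloxide; the new C8 centre is removed in step 15, so its configuration is immaterial.

Step 13
Reactants: 24 diol
Product: 25 oxepine-closed C8 alcohol
Conditions: Bi(OTf)3 (5 mol %), CH2Cl2, 0 °C → rt
Reagents that add atoms: none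
Why: Acid ionises only the benzylic C11 alcohol, and the cation is captured by an ortho carbon of the electron-rich, symmetrically substituted aryl ether in an intramolecular Friedel–Crafts alkylation that closes the oxepine (possible because C11 and the C10 oxygen are cis on the cyclopentane), with the phenyl group expected to take the less hindered orientation away from the C8–C9 bridge under reversible conditions.

Step 14
Reactants: 25 oxepine alcohol
Product: 26 O-alkyl imidazole-1-carbothioate at C8
Conditions: 1,1'-thiocarbonyldiimidazole, DMAP (cat.), ClCH2CH2Cl, 70 °C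
Reagents that add atoms: 1,1'-thiocarbonyldiimidazole, S=C(n1ccnc1)n1ccnc1
Why: Thioacylation of the one remaining secondary alcohol without strong base prepares the Barton–McCombie deoxygenation.

Step 15
Reactants: 26 thiocarbonyl derivative
Product: 27 bis(benzyl) ether of the deformyl core
Conditions: Bu3SnH, AIBN, toluene, 100 °C
Reagents that add atoms: none
Why: Barton–McCombie radical deoxygenation replaces the C8 oxygen by hydrogen through a secondary cyclopentyl radical that excess tin hydride reduces faster than any C–C fragmentation, and no stereocentre is affected.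

Step 16
Reactants: 27 bis(benzyl) ether
Product: 28 free resorcinol core
Conditions: H2 (1 atm), Pd/C, EtOAc–EtOH, rt
Reagents that add atoms: none
Why: Catalytic hydrogenolysis cleaves the two benzyl ethers, while the tertiary alkyl aryl ether at C10, the C11–aryl bonds and the unactivated cyclopropane are inert under these mild conditions.

Step 17
Reactants: 28 resorcinol core
Product: 29 psiguadial A
Conditions: Cl2CHOMe, TiCl4, CH2Cl2, −78 → 0 °C; then 1 M HCl
Reagents that add atoms: dichloromethyl methyl ether, COC(Cl)Cl; water, O
Why: Rieche formylation attacks the only two free ring positions, each ortho or para to all three oxygens, so double formylation gives the dialdehyde directly, and ionisation of the C10–O bond is disfavoured because C10 is now a bridgehead.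

**Compound list**

1 | (+)-2-carene, (1S,6R)-3,7,7-trimethylbicyclo[4.1.0]hept-2-ene | CC1=C[C@H]2[C@@H](CC1)C2(C)C | starting material
2 | ozonide of 1 (1,2,4-trioxolane across the former alkene) | CC12OOC(O1)[C@H]1[C@@H](CC2)C1(C)C | intermediate
3 | (1S,3R)-2,2-dimethyl-3-(3-oxobutyl)cyclopropane-1-carbaldehyde (cis) | O=C[C@H]1[C@@H](CCC(C)=O)C1(C)C | intermediate
4 | methyl enol ether of the homologated aldehyde (E/Z mixture) | COC=C[C@H]1[C@@H](CCC(C)=O)C1(C)C | intermediate
5 | 2-[(1S,3R)-2,2-dimethyl-3-(3-oxobutyl)cyclopropyl]acetaldehyde | O=CC[C@H]1[C@@H](CCC(C)=O)C1(C)C | intermediate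
6 | (1S,7R)-4,8,8-trimethylbicyclo[5.1.0]oct-3-ene | CC1=CC[C@H]2[C@@H](CC1)C2(C)C | intermediate
7 | B-alkyl-9-borabicyclo[3.3.1]nonane (boron on C10, trans to the C1 methyl) | C[C@H]1CC[C@@H]2[C@H](C[C@@H]1B1C3CCCC1CCC3)C2(C)C | intermediate
8 | (1S,3S,4S,7R)-4,8,8-trimethylbicyclo[5.1.0]octan-3-ol | C[C@H]1CC[C@@H]2[C@H](C[C@@H]1O)C2(C)C | intermediate
9 | (1S,4S,7R)-4,8,8-trimethylbicyclo[5.1.0]octan-3-one | C[C@H]1CC[C@@H]2[C@H](CC1=O)C2(C)C | intermediate
10 | lithium enolate of 9 (C10=C6) | C[C@H]1CC[C@@H]2[C@H](C=C1[O-])C2(C)C.[Li+] | intermediate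
11 | (1R,4S,7R)-4,8,8-trimethylbicyclo[5.1.0]oct-2-en-3-yl trifluoromethanesulfonate | C[C@H]1CC[C@@H]2[C@H](C=C1OS(=O)(=O)C(F)(F)F)C2(C)C | intermediate
12 | 3,5-bis(benzyloxy)phenol | Oc1cc(OCc2ccccc2)cc(OCc2ccccc2)c1 | starting material
13 | (1R,4S,7R)-3-[3,5-bis(benzyloxy)phenoxy]-4,8,8-trimethylbicyclo[5.1.0]oct-2-ene | C[C@H]1CC[C@@H]2[C@H](C=C1Oc1cc(OCc3ccccc3)cc(OCc3ccccc3)c1)C2(C)C | intermediate
14 | trichloroacetyl chloride | ClC(=O)C(Cl)(Cl)Cl | starting material
15 | dichloroketene | ClC(Cl)=C=O | intermediate
16 | 2,2-dichloro-3-aryloxy cyclobutanone cis-fused at C6–C10 (C8 carbonyl on C6, CCl2 on C10, four-membered ring anti to the cyclopropane CMe2 and the C1 methyl) | C[C@H]1CC[C@@H]2[C@H]([C@@H]3C(=O)C(Cl)(Cl)[C@@]31Oc1cc(OCc4ccccc4)cc(OCc4ccccc4)c1)C2(C)C | intermediate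
17 | dechlorinated cis-fused 3-aryloxy cyclobutanone (C8 ketone, C9 methylene) | C[C@H]1CC[C@@H]2[C@H]([C@@H]3C(=O)C[C@@]31Oc1cc(OCc4ccccc4)cc(OCc4ccccc4)c1)C2(C)C | intermediate
18 | (E)-(2-bromoprop-1-en-1-yl)benzene | C/C(Br)=C\c1ccccc1 | starting material
19 | (Z)-1-phenylprop-1-en-2-yllithium | C/C([Li])=C\c1ccccc1 | intermediate
20 | (E)-1-phenylprop-1-en-2-ylcerium dichloride | C/C([Ce](Cl)Cl)=C\c1ccccc1 | intermediate
21 | tertiary cyclobutanol with the (E)-1-phenylprop-1-en-2-yl group on C8 (hydroxyl syn to the seven-membered ring) | C[C@H]1CC[C@@H]2[C@H]([C@@H]3[C@@](O)(/C(C)=C/c4ccccc4)C[C@@]31Oc1cc(OCc4ccccc4)cc(OCc4ccccc4)c1)C2(C)C | intermediate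
22 | epoxy cyclobutanol, as 21 with a (2R,3S)-2-methyl-3-phenyloxiran-2-yl group on C8 | C[C@H]1CC[C@@H]2[C@H]([C@@H]3[C@@](O)([C@]4(C)O[C@H]4c4ccccc4)C[C@@]31Oc1cc(OCc5ccccc5)cc(OCc5ccccc5)c1)C2(C)C | intermediate
23 | cyclopentanone (C8 ketone) with quaternary C7 bearing CH3 and (S)-CH(OH)Ph, C10 aryl ether retained | C[C@H]1CC[C@@H]2[C@H]([C@@H]3[C@@](C)([C@@H](O)c4ccccc4)C(=O)C[C@@]31Oc1cc(OCc5ccccc5)cc(OCc5ccccc5)c1)C2(C)C | intermediate
24 | C8,C11-diol from reduction of 23 (C8 configuration not controlled) | C[C@H]1CC[C@@H]2[C@H]([C@@H]3[C@@](C)([C@@H](O)c4ccccc4)C(O)C[C@@]31Oc1cc(OCc5ccccc5)cc(OCc5ccccc5)c1)C2(C)C | intermediate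
25 | oxepine-closed pentacycle with C8 hydroxyl and two benzyl ethers | C[C@H]1CC[C@@H]2[C@H]([C@@H]3[C@]4(C)C(O)C[C@@]31Oc1cc(OCc5ccccc5)cc(OCc5ccccc5)c1[C@@H]4c1ccccc1)C2(C)C | intermediate
26 | O-(C8) imidazole-1-carbothioate of 25 | C[C@H]1CC[C@@H]2[C@H]([C@@H]3[C@]4(C)C(OC(=S)n5ccnc5)C[C@@]31Oc1cc(OCc5ccccc5)cc(OCc5ccccc5)c1[C@@H]4c1ccccc1)C2(C)C | intermediate
27 | bis(benzyl) ether of the deformyl core (C8 methylene) | C[C@H]1CC[C@@H]2[C@H]([C@@H]3[C@]4(C)CC[C@@]31Oc1cc(OCc5ccccc5)cc(OCc5ccccc5)c1[C@@H]4c1ccccc1)C2(C)C | intermediate
28 | deformyl core with free resorcinol hydroxyls | C[C@H]1CC[C@@H]2[C@H]([C@@H]3[C@]4(C)CC[C@@]31Oc1cc(O)cc(O)c1[C@@H]4c1ccccc1)C2(C)C | intermediate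
29 | psiguadial A | C[C@H]1CC[C@@H]2[C@H]([C@@H]3[C@]4(C)CC[C@@]31Oc1c(C=O)c(O)c(C=O)c(O)c1[C@@H]4c1ccccc1)C2(C)C | target

**Step count.** Total: 17 steps. Longest linear sequence: 17 steps, from 1 to 29; compounds 12, 14 and 18 are purchased.

**Steps most likely to fail**

Step 11. The epoxide may ionise at the benzylic C11–O bond instead of C7–O and then undergo shifts other than ring expansion, the C9 methylene may migrate, or the Lewis-acid-bound aldol may fragment by retro-aldol cleavage. The fallback changes the substrate class. Setting out from 22, the tertiary alcohol would be silylated with N-(trimethylsilyl)imidazole (CH2Cl2, rt) to the epoxy trimethylsilyl ether F1. F1 would then be rearranged with TiCl4 in CH2Cl2 at −78 °C in the Suzuki–Tsuchihashi manner, where no free hydroxyl can chelate or protonate the oxirane and the silyloxy group drives the anti 1,2-shift. Aqueous work-up comes back to the route at 23.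

Step 10. Facial discrimination on the hindered alkene beside the quaternary carbinol may be poor if catalyst and substrate bias are mismatched, and the dioxirane may oxidise the electron-rich aryl ether. The fallback replaces the dioxirane by a metal-oxo epoxidation. Setting out from 21, a Jacobsen–Katsuki epoxidation would be used: Mn(salen)Cl catalyst of the handedness that delivers oxygen to the required face, NaOCl, 4-phenylpyridine N-oxide, CH2Cl2, 0 °C. This reaction type is reliable for trisubstituted styrenes that contain a cis-β-methylstyrene unit. It comes back to the route directly at 22.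

Step 7. C–O reductive elimination at the hindered alkenylpalladium aryloxide may be slow, or the alkoxide base may attack sulfur and return the ketone enolate. The fallback moves the C–O bond formation to copper. Setting out from 11, Miyaura borylation (B2pin2, PdCl2(PPh3)2, PPh3, KOPh, toluene, 50 °C) would give the alkenyl pinacol boronate F2. F2 would be coupled with phenol 12 by a Chan–Lam–Evans reaction (Cu(OAc)2, pyridine, 4 Å molecular sieves, air, CH2Cl2, rt), which comes back to the route at 13.

**Further compounds**

F1 | step 11 | trimethylsilyl ether of epoxy cyclobutanol 22 | C[C@H]1CC[C@@H]2[C@H]([C@@H]3[C@@](O[Si](C)(C)C)([C@]4(C)O[C@H]4c4ccccc4)C[C@@]31Oc1cc(OCc5ccccc5)cc(OCc5ccccc5)c1)C2(C)C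
F0 | step 10 | none | none
F2 | step 7 | 2-[(1S,4S,7R)-4,8,8-trimethylbicyclo[5.1.0]oct-2-en-3-yl]-4,4,5,5-tetramethyl-1,3,2-dioxaborolane | C[C@H]1CC[C@@H]2[C@H](C=C1B1OC(C)(C)C(C)(C)O1)C2(C)C
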